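The chemist with four flasks to rank needs one number per flask: how far the catalyst gets while the feed still runs.

| flask | starting material | catalyst | temperature | remark | time |
|---|---|---|---|---|---|
| maple | 0.067 M (fed, over 20 min) | 5.8 mol% | 4 °C | run made earlier |  |
| elm | 0.15 M (fed, over 20 min) | 5.8 mol% | 45 °C | run made earlier |  |
| oak | 0.10 M (fed, over 20 min) | 8.7 mol% | 4 °C | run made earlier |  |
| delta | 0.10 M (fed, over 20 min) | 5.8 mol% | 60 °C |  | 20 min |
| gamma | 0.10 M (fed, over 20 min) | 5.8 mol% | 35 °C |  | 20 min |
| beta | 0.10 M (fed, over 20 min) | 5.8 mol% | −15 °C |  | 20 min |
| eta | 0.10 M (fed, over 20 min) | 5.8 mol% | 10 °C |  | 20 min |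

- maple (time / min: target / %): 15.0: 0.3; 20.0: 0; 30.0: 0.7; 50.0: 0; 80.0: 1.2; 120: 1.3; 180: 2.4
- elm (time / min: target / %): 3.00: 0.6; 6.00: 2.4; 10.0: 6.0; 12.0: 7.8; 15.0: 9.7; 20.0: 14.9; 25.0: 19.2
- oak (time / min: target / %): 15.0: 0.7; 50.0: 0.6; 90.0: 1.8; 120: 2.5; 180: 5.1

(scatter of a reading: 0.5 percentage points)

- which flask leads in amount of target, in percent of the starting material charged ("all alike" within 1.5 percentage points) (delta / gamma / beta / eta / all alike)
- how much target is there at the end, in percent of the starting material charged: delta
- how much target is there at the end, in percent of the starting material charged: gamma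
- how much target is there at the end, in percent of the starting material charged: beta
- how much target is there at the end, in percent of the starting material charged: eta

- the numbers in the tables scatter by 0.5 percentage points (one standard deviation)
- percentages count the whole charge, also what has not yet gone in
- a reading or a percentage of target counts all its forms, free or not

Define the feed number as the pseudo-first-order rate at which whole catalyst turns what has gone in into target, multiplied by the dosing time. Solve it at both ends, taking the rate as first order in what has gone in and not yet turned, with the catalyst whole. For a small feed number the material present rises as a ramp, so the target at the end of the feed is half the feed number. For a large one the target trails the feed, and the fraction is one minus its inverse. Join them: fraction = 1 − (1 − exp(−x))/x.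

Read the cold end from oak. Scaled to the recipe's catalyst, its last reading gives 0.00378. Doubt it, since that is one small reading, but maple, with another charge, gives 0.00398.

Read the hot end from elm's ramp at 10.0 min: 0.480 on its own charge, 0.320 on the recipe's. The Arrhenius line through both ends reads an apparent activation energy of 79.4 kJ mol⁻¹.

So delta has 1.24, and the join gives 42.6%. Object at once: elm's own join gives 20.6% at 20.0 min, yet it reads 14.9%, a ratio of 0.724. Elm falls short of its join, so carry that ratio over, as a guess, and commit to 30.8% for delta.

Gamma, left without that ratio, has 0.121, which gives 5.81%. Eta and beta sit at the small end, with 0.392% and 0.0150%. So reckoned, delta leads, with more target than any of the other three.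

The forecast also names delta as the leader, but differs on the amount there: 7% (range 3.5% to 25%), “with the catalyst dying fast”. For gamma, beta and eta, in that order, it gives 5.5%, 0.03% and 0.4%.

The flasks give 27.1% for delta, 6.28% for gamma, 0% for beta and 0.202% for eta.

    starting material → intermediate (k = 1.20 min⁻¹, Ea = 90.0 kJ mol⁻¹)
    catalyst + intermediate → catalyst + target (k = 1.40 L mol⁻¹ min⁻¹, Ea = 69.0 kJ mol⁻¹)
    2 starting material → self-condensation product (k = 0.870 L mol⁻¹ min⁻¹, Ea = 48.0 kJ mol⁻¹)
    catalyst + target ⇌ idle complex (K = 110 L mol⁻¹, k = 14.0 L mol⁻¹ min⁻¹, Ea = 37.0 kJ mol⁻¹, ΔH = −14.0 kJ mol⁻¹)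
    (constants at 35 °C)

Delta held starting material at 0.298% at 10.0 min and 0.298% at 20.0 min, while intermediate rose from 39.2% to 72.6%, target, idle complex counted in, from 10.4% to 27.1%, and free catalyst fell from 66.5% to 37.9% of its charge, with idle complex at 62.1% of the catalyst charged. Against the 42.6% joined from its feed number 1.24, delta gave 27.1%; gamma, at 0.121, gave 6.28% against 5.81%, with free catalyst at 95.4% at 10.0 min and 76.4% at 20.0 min.

The earlier runs and the new flask were generated by integration with made-up constants.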